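**Retrosynthetic overview**

1. Target 27 ← methoxymethyl removal and saponification ← Z-selective Still–Gennari olefination (C7'=C8') ← ester-to-aldehyde reduction of the bis(E-γ,δ-unsaturated ester) 22.
2. Feature used: each side chain on C2/C2' of the pyran rings (rings B and B') holds an E-trisubstituted C3'=C4' alkene followed by the C5'–C6' bond of a 1,5-diene. Both C5'–C6' bonds are cut together (double Johnson–Claisen) to the bis(isopropenyl carbinol) 18 and triethyl orthoacetate 19.
3. 18 ← isopropenylmagnesium bromide + C3' dialdehyde 16 ← oxidative cleavage of both prenyl termini of the bichroman 14.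
4. 14 ← C5–C5' bond between the benzene rings (rings A and A') by Negishi coupling of the 2S and 2R 5-bromochromans 11 and 10; pairing the antipodes sets the 2R,2'S relationship.
5. Ring order: pyran ring B is closed first, on the monomer (phenol 1 + citral, oxa-6π closure, racemic; antipodes separated after bromination); ring A comes from 1; no ring is formed after step 1.

Key step: step 10

Remark: the target leaves the C5–C5' axis undefined; with one 2R and one 2S half the two axial forms are mirror images, so every bichroman from 14 on is treated as one racemic diastereomer and no axial control is attempted.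

**Route**

Step 1
Reactants: 1 4-methoxy-2-methylphenol; 2 citral (E/Z mixture)
Product: 5 (±)-6-methoxy-2,8-dimethyl-2-(4-methylpent-3-en-1-yl)-2H-chromene, via benzodioxaborin 3 (not isolated), via ortho-quinone methide 4 (not isolated)
Conditions: PhB(OH)2 (1.2 equiv), AcOH (catalytic), toluene, reflux, azeotropic removal of water
Reagents that add atoms: none
Why: Boron-templated ortho-hydroxyalkylation of the phenol at its only free ortho carbon gives 3, which on heating expels the boron unit to 4, and oxa-6π-electrocyclisation closes the pyran ring (phenol–enal condensation to a 2H-chromene); C2 forms without control as the racemate, which is wanted because both antipodes are used.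

Step 2
Reactants: 5 (±)-6-methoxy-2,8-dimethyl-2-(4-methylpent-3-en-1-yl)-2H-chromene
Product: 6 (±)-6-methoxy-2,8-dimethyl-2-(4-methylpent-3-en-1-yl)chromane
Conditions: H2 (1 atm), RhCl(PPh3)3 (5 mol%), toluene/EtOH, 25 °C
Reagents that add atoms: none
Why: Homogeneous rhodium-catalysed hydrogenation discriminates by substitution, so the cis-disubstituted styrenic C3=C4 bond should be saturated while the trisubstituted side-chain alkene and the aryl ethers stay untouched; no stereocentre is formed.

Step 3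
Reactants: 6 (±)-6-methoxy-2,8-dimethyl-2-(4-methylpent-3-en-1-yl)chromane
Product: 7 (±)-2,8-dimethyl-2-(4-methylpent-3-en-1-yl)chroman-6-ol
Conditions: NaSEt (4 equiv), DMF, 130 °C; then 1 M HCl
Reagents that add atoms: none
Why: Nucleophilic demethylation (SN2 at the methyl group by thiolate) frees the C6 phenol, while the tertiary alkyl–oxygen bond of the pyran ring cannot be attacked in this way and the alkene is inert to the base.

Step 4
Reactants: 7 (±)-2,8-dimethyl-2-(4-methylpent-3-en-1-yl)chroman-6-ol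
Product: 8 (±)-5-bromo-2,8-dimethyl-2-(4-methylpent-3-en-1-yl)chroman-6-ol
Conditions: NBS (1.0 equiv), CH2Cl2 (dry), −78 → −30 °C, dark
Reagents that add atoms: N-bromosuccinimide, O=C1CCC(=O)N1Br
Why: Electrophilic aromatic bromination ortho to the free hydroxyl should go to C5, the position next to the ring-fusion carbon C4a that is the more reactive ortho site of 6-chromanols of the δ-tocopherol type, and in a cold, dry, non-nucleophilic medium the phenol should capture the reagent before the side-chain alkene does.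

Step 5
Reactants: 8 (±)-5-bromo-2,8-dimethyl-2-(4-methylpent-3-en-1-yl)chroman-6-ol
Product: 9 (±)-5-bromo-6-(methoxymethoxy)-2,8-dimethyl-2-(4-methylpent-3-en-1-yl)chromane
Conditions: NaH, THF/DMF, 0 °C; MOMCl, 0 → 25 °C
Reagents that add atoms: chloromethyl methyl ether, COCCl
Why: Williamson-type O-alkylation of the phenoxide gives the methoxymethyl acetal, which withstands the organolithium, Grignard, hydride and amide-base steps that follow.

Step 6
Reactants: 9 (±)-5-bromo-6-(methoxymethoxy)-2,8-dimethyl-2-(4-methylpent-3-en-1-yl)chromane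
Product: 10 (2R)-5-bromo-6-(methoxymethoxy)-2,8-dimethyl-2-(4-methylpent-3-en-1-yl)chromane; 11 its (2S) antipode, from the same separation
Conditions: preparative SFC, cellulose tris(3,5-dimethylphenylcarbamate) phase, CO2/i-PrOH, 35 °C
Reagents that add atoms: none
Why: Enantiomer separation on a polysaccharide carbamate phase, the class of phase that resolves C2 epimers of 2-methyl-2-alkylchroman ethers, fixes the configuration at C2 for each half; both fractions are used, so nothing is discarded.

Step 7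
Reactants: 11 (2S)-5-bromo-6-(methoxymethoxy)-2,8-dimethyl-2-(4-methylpent-3-en-1-yl)chromane; 10 (2R)-5-bromo-6-(methoxymethoxy)-2,8-dimethyl-2-(4-methylpent-3-en-1-yl)chromane
Product: 14 (2R,2'S)-6,6'-bis(methoxymethoxy)-2,2',8,8'-tetramethyl-2,2'-bis(4-methylpent-3-en-1-yl)-5,5'-bichromane, via aryllithium 12 (not isolated), via arylzinc chloride 13 (not isolated)
Conditions: 11, t-BuLi (2.1 equiv), THF, −78 °C; ZnCl2, −78 → 25 °C; then 10, Pd2(dba)3 (2.5 mol%), 2-dicyclohexylphosphino-2',6'-diisopropoxybiphenyl (10 mol%), THF/NMP, 70 °C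
Reagents that add atoms: none
Why: Bromine–lithium exchange and transmetalation give the 2S arylzinc chloride, and Negishi coupling with the 2R bromide under a bulky dialkylbiarylphosphine–palladium catalyst, a system known to form tetra-ortho-substituted biaryls, makes the C5–C5' bond; using one antipode as nucleophile and the other as electrophile sets the 2R,2'S relationship.

Step 8
Reactants: 14 (2R,2'S)-6,6'-bis(methoxymethoxy)-2,2',8,8'-tetramethyl-2,2'-bis(4-methylpent-3-en-1-yl)-5,5'-bichromane
Product: 16 3,3'-[(2R,2'S)-6,6'-bis(methoxymethoxy)-2,2',8,8'-tetramethyl-5,5'-bichromane-2,2'-diyl]dipropanal, via tetraol 15 (not isolated)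
Conditions: OsO4 (2 mol%), NaIO4 (6 equiv), 2,6-lutidine (4 equiv), dioxane/H2O 3:1, 25 °C
Reagents that add atoms: osmium tetroxide, O=[Os](=O)(=O)=O; sodium periodate, [Na+].[O-]I(=O)(=O)=O
Why: Lemieux–Johnson oxidation, in which osmylation of the two trisubstituted alkenes and periodate cleavage of the glycols in the same pot give the C3' aldehydes, leaves the aryl rings, the acetals and the C2 centres untouched.

Step 9
Reactants: 16 3,3'-[(2R,2'S)-6,6'-bis(methoxymethoxy)-2,2',8,8'-tetramethyl-5,5'-bichromane-2,2'-diyl]dipropanal; 17 isopropenylmagnesium bromide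
Product: 18 5,5'-[(2R,2'S)-6,6'-bis(methoxymethoxy)-2,2',8,8'-tetramethyl-5,5'-bichromane-2,2'-diyl]bis(2-methylpent-1-en-3-ol), mixture of carbinol epimers
Conditions: 17 (3 equiv), THF, −78 → 0 °C; aqueous NH4Cl
Reagents that add atoms: none
Why: 1,2-Addition of the vinylic Grignard reagent to both aldehydes gives the secondary 2-methylallylic alcohols; the new C3' carbinol centres form without control, which is acceptable because step 10 erases them.

Step 10
Reactants: 18 5,5'-[(2R,2'S)-6,6'-bis(methoxymethoxy)-2,2',8,8'-tetramethyl-5,5'-bichromane-2,2'-diyl]bis(2-methylpent-1-en-3-ol); 19 triethyl orthoacetate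
Product: 22 diethyl (4E,4'E)-7,7'-[(2R,2'S)-6,6'-bis(methoxymethoxy)-2,2',8,8'-tetramethyl-5,5'-bichromane-2,2'-diyl]bis(4-methylhept-4-enoate), via bis(mixed orthoester) 20 (not isolated), via bis(ketene acetal) 21 (not isolated)
Conditions: 19 (10 equiv), EtCO2H (0.1 equiv), 138 °C, EtOH distilled off
Reagents that add atoms: none
Why: Under propionic acid catalysis each C3' carbinol oxygen exchanges for one ethoxy group of the orthoester (20) and loses ethanol to the mixed ketene acetal 21, an allyl vinyl ether that undergoes a concerted suprafacial [3,3]-sigmatropic shift through a chair transition state, forming C5'–C6' in each chain and moving the alkene from the isopropenyl group to C3'=C4'. The closest known reaction type is the Johnson orthoester Claisen rearrangement of secondary 2-methylallylic alcohols to E-configured γ,δ-unsaturated esters, here run twice in one molecule. No ring is closed and no stereocentre is created; the C3' carbinol centres are erased, so every epimer of 18 converges on the same product. The selectivity required is E geometry at both C3'=C4' bonds, and the substrate secures it because the C1'–C2' chain on the carbinol carbon sits pseudo-equatorial in the chair, the pseudo-axial alternative that leads to Z being penalised by a 1,3-diaxial contact with the ethoxy group of the ketene acetal. The weak acid and the absence of water should leave the methoxymethyl acetals, the pyran ethers and the C2 centres untouched, and removal of ethanol drives both exchanges to completion.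

Step 11
Reactants: 22 diethyl (4E,4'E)-7,7'-[(2R,2'S)-6,6'-bis(methoxymethoxy)-2,2',8,8'-tetramethyl-5,5'-bichromane-2,2'-diyl]bis(4-methylhept-4-enoate)
Product: 23 (4E,4'E)-7,7'-[(2R,2'S)-6,6'-bis(methoxymethoxy)-2,2',8,8'-tetramethyl-5,5'-bichromane-2,2'-diyl]bis(4-methylhept-4-enal)
Conditions: i-Bu2AlH (2.3 equiv), CH2Cl2, −78 °C; MeOH, then aqueous potassium sodium tartrate
Reagents that add atoms: none
Why: Partial ester reduction, in which the tetrahedral aluminium hemiacetal persists at −78 °C so that the aldehyde is released only after the hydride has been quenched.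

Step 12
Reactants: 23 (4E,4'E)-7,7'-[(2R,2'S)-6,6'-bis(methoxymethoxy)-2,2',8,8'-tetramethyl-5,5'-bichromane-2,2'-diyl]bis(4-methylhept-4-enal); 24 ethyl 2-[bis(2,2,2-trifluoroethoxy)phosphoryl]propanoate
Product: 25 diethyl (2Z,6E,2'Z,6'E)-9,9'-[(2R,2'S)-6,6'-bis(methoxymethoxy)-2,2',8,8'-tetramethyl-5,5'-bichromane-2,2'-diyl]bis(2,6-dimethylnona-2,6-dienoate)
Conditions: 24 (3 equiv), KN(SiMe3)2 (2.9 equiv), 18-crown-6 (6 equiv), THF, −78 °C; then 23
Reagents that add atoms: none
Why: Still–Gennari olefination, in which the electron-poor bis(trifluoroethyl) phosphonate and a dissociated potassium counter-ion let elimination from the kinetically formed adduct outrun its equilibration, should give the Z-configured 2-methyl-2-enoate (ester cis to the chain) at both C7'=C8' bonds.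

Step 13
Reactants: 25 diethyl (2Z,6E,2'Z,6'E)-9,9'-[(2R,2'S)-6,6'-bis(methoxymethoxy)-2,2',8,8'-tetramethyl-5,5'-bichromane-2,2'-diyl]bis(2,6-dimethylnona-2,6-dienoate)
Product: 26 diethyl (2Z,6E,2'Z,6'E)-9,9'-[(2R,2'S)-6,6'-dihydroxy-2,2',8,8'-tetramethyl-5,5'-bichromane-2,2'-diyl]bis(2,6-dimethylnona-2,6-dienoate)
Conditions: HCl (0.5 M in EtOH), 40 °C
Reagents that add atoms: none
Why: Acid-catalysed acetal exchange with the solvent removes both methoxymethyl groups as volatile formaldehyde acetals, ethanol as solvent keeps the ethyl esters as they are, and the isolated trisubstituted alkenes and Z-enoates should tolerate the dilute acid.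

Step 14
Reactants: 26 diethyl (2Z,6E,2'Z,6'E)-9,9'-[(2R,2'S)-6,6'-dihydroxy-2,2',8,8'-tetramethyl-5,5'-bichromane-2,2'-diyl]bis(2,6-dimethylnona-2,6-dienoate)
Product: 27 (2Z,6E,2'Z,6'E)-9,9'-[(2R,2'S)-6,6'-dihydroxy-2,2',8,8'-tetramethyl-5,5'-bichromane-2,2'-diyl]bis(2,6-dimethylnona-2,6-dienoic acid), the target
Conditions: LiOH (10 equiv), THF/EtOH/H2O (degassed), 40 °C, argon; then 1 M HCl to pH 3
Reagents that add atoms: lithium hydroxide, [Li+].[OH-]
Why: Saponification by acyl–oxygen cleavage hydrolyses both hindered Z-enoates, exclusion of oxygen protects the electron-rich phenoxides, and the Z geometry should hold because the carboxylate formed is not deprotonated further under these conditions.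

**Compound list**

1 | 4-methoxy-2-methylphenol | COc1ccc(O)c(C)c1 | starting material
2 | citral (3,7-dimethylocta-2,6-dienal, E/Z mixture) | CC(C)=CCCC(C)=CC=O | starting material
3 | 4-(2,6-dimethylhepta-1,5-dien-1-yl)-6-methoxy-8-methyl-2-phenyl-4H-1,3,2-benzodioxaborinine (racemic, formed in the flask) | COc1cc(C)c2OB(c3ccccc3)OC(C=C(C)CCC=C(C)C)c2c1 | intermediate
4 | 6-(3,7-dimethylocta-2,6-dien-1-ylidene)-4-methoxy-2-methylcyclohexa-2,4-dien-1-one (formed in the flask) | COC1=CC(=CC=C(C)CCC=C(C)C)C(=O)C(C)=C1 | intermediate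
5 | (±)-6-methoxy-2,8-dimethyl-2-(4-methylpent-3-en-1-yl)-2H-chromene | COc1cc(C)c2OC(C)(CCC=C(C)C)C=Cc2c1 | intermediate
6 | (±)-6-methoxy-2,8-dimethyl-2-(4-methylpent-3-en-1-yl)chromane | COc1cc(C)c2OC(C)(CCC=C(C)C)CCc2c1 | intermediate
7 | (±)-2,8-dimethyl-2-(4-methylpent-3-en-1-yl)chroman-6-ol | Oc1cc(C)c2OC(C)(CCC=C(C)C)CCc2c1 | intermediate
8 | (±)-5-bromo-2,8-dimethyl-2-(4-methylpent-3-en-1-yl)chroman-6-ol | Oc1cc(C)c2OC(C)(CCC=C(C)C)CCc2c1Br | intermediate
9 | (±)-5-bromo-6-(methoxymethoxy)-2,8-dimethyl-2-(4-methylpent-3-en-1-yl)chromane | COCOc1cc(C)c2OC(C)(CCC=C(C)C)CCc2c1Br | intermediate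
10 | (2R)-5-bromo-6-(methoxymethoxy)-2,8-dimethyl-2-(4-methylpent-3-en-1-yl)chromane | CC(C)=CCC[C@]1(C)CCc2c(c(C)cc(OCOC)c2Br)O1 | intermediate
11 | (2S)-5-bromo-6-(methoxymethoxy)-2,8-dimethyl-2-(4-methylpent-3-en-1-yl)chromane | CC(C)=CCC[C@@]1(C)CCc2c(c(C)cc(OCOC)c2Br)O1 | intermediate
12 | [(2S)-6-(methoxymethoxy)-2,8-dimethyl-2-(4-methylpent-3-en-1-yl)chroman-5-yl]lithium (formed in the flask) | CC(C)=CCC[C@@]1(C)CCc2c(c(C)cc(OCOC)c2[Li])O1 | intermediate
13 | chloro[(2S)-6-(methoxymethoxy)-2,8-dimethyl-2-(4-methylpent-3-en-1-yl)chroman-5-yl]zinc (formed in the flask) | CC(C)=CCC[C@@]1(C)CCc2c(c(C)cc(OCOC)c2[Zn]Cl)O1 | intermediate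
14 | (2R,2'S)-6,6'-bis(methoxymethoxy)-2,2',8,8'-tetramethyl-2,2'-bis(4-methylpent-3-en-1-yl)-5,5'-bichromane | CC(C)=CCC[C@@]1(C)CCc2c(c(C)cc(OCOC)c2-c2c(OCOC)cc(C)c3c2CC[C@@](C)(CCC=C(C)C)O3)O1 | intermediate
15 | 5,5'-[(2R,2'S)-6,6'-bis(methoxymethoxy)-2,2',8,8'-tetramethyl-5,5'-bichromane-2,2'-diyl]bis(2-methylpentane-2,3-diol), carbinol epimers (formed in the flask) | CC(C)(O)C(O)CC[C@@]1(C)CCc2c(c(C)cc(OCOC)c2-c2c(OCOC)cc(C)c3c2CC[C@@](C)(CCC(O)C(C)(C)O)O3)O1 | intermediate
16 | 3,3'-[(2R,2'S)-6,6'-bis(methoxymethoxy)-2,2',8,8'-tetramethyl-5,5'-bichromane-2,2'-diyl]dipropanal | O=CCC[C@@]1(C)CCc2c(c(C)cc(OCOC)c2-c2c(OCOC)cc(C)c3c2CC[C@@](C)(CCC=O)O3)O1 | intermediate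
17 | isopropenylmagnesium bromide | C=C(C)[Mg]Br | starting material
18 | 5,5'-[(2R,2'S)-6,6'-bis(methoxymethoxy)-2,2',8,8'-tetramethyl-5,5'-bichromane-2,2'-diyl]bis(2-methylpent-1-en-3-ol), carbinol epimers | C=C(C)C(O)CC[C@@]1(C)CCc2c(c(C)cc(OCOC)c2-c2c(OCOC)cc(C)c3c2CC[C@@](C)(CCC(O)C(C)=C)O3)O1 | intermediate
19 | triethyl orthoacetate | CC(OCC)(OCC)OCC | starting material
20 | bis(1,1-diethoxyethyl) ether of 18 (formed in the flask) | C=C(C)C(OC(C)(OCC)OCC)CC[C@@]1(C)CCc2c(c(C)cc(OCOC)c2-c2c(OCOC)cc(C)c3c2CC[C@@](C)(CCC(OC(C)(OCC)OCC)C(C)=C)O3)O1 | intermediate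
21 | bis(1-ethoxyvinyl) ether of 18 (formed in the flask) | C=C(C)C(OC(=C)OCC)CC[C@@]1(C)CCc2c(c(C)cc(OCOC)c2-c2c(OCOC)cc(C)c3c2CC[C@@](C)(CCC(OC(=C)OCC)C(C)=C)O3)O1 | intermediate
22 | diethyl (4E,4'E)-7,7'-[(2R,2'S)-6,6'-bis(methoxymethoxy)-2,2',8,8'-tetramethyl-5,5'-bichromane-2,2'-diyl]bis(4-methylhept-4-enoate) | CCOC(=O)CC/C(C)=C/CC[C@@]1(C)CCc2c(c(C)cc(OCOC)c2-c2c(OCOC)cc(C)c3c2CC[C@@](C)(CC/C=C(\C)CCC(=O)OCC)O3)O1 | intermediate
23 | (4E,4'E)-7,7'-[(2R,2'S)-6,6'-bis(methoxymethoxy)-2,2',8,8'-tetramethyl-5,5'-bichromane-2,2'-diyl]bis(4-methylhept-4-enal) | O=CCC/C(C)=C/CC[C@@]1(C)CCc2c(c(C)cc(OCOC)c2-c2c(OCOC)cc(C)c3c2CC[C@@](C)(CC/C=C(\C)CCC=O)O3)O1 | intermediate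
24 | ethyl 2-[bis(2,2,2-trifluoroethoxy)phosphoryl]propanoate | CCOC(=O)C(C)P(=O)(OCC(F)(F)F)OCC(F)(F)F | starting material
25 | diethyl (2Z,6E,2'Z,6'E)-9,9'-[(2R,2'S)-6,6'-bis(methoxymethoxy)-2,2',8,8'-tetramethyl-5,5'-bichromane-2,2'-diyl]bis(2,6-dimethylnona-2,6-dienoate) | C/C(=C/CC/C(C)=C/CC[C@@]1(C)CCc2c(c(C)cc(OCOC)c2-c2c(OCOC)cc(C)c3c2CC[C@@](C)(CC/C=C(\C)CC/C=C(/C)C(=O)OCC)O3)O1)C(=O)OCC | intermediate
26 | diethyl (2Z,6E,2'Z,6'E)-9,9'-[(2R,2'S)-6,6'-dihydroxy-2,2',8,8'-tetramethyl-5,5'-bichromane-2,2'-diyl]bis(2,6-dimethylnona-2,6-dienoate) | C/C(=C/CC/C(C)=C/CC[C@@]1(C)CCc2c(c(C)cc(O)c2-c2c(O)cc(C)c3c2CC[C@@](C)(CC/C=C(\C)CC/C=C(/C)C(=O)OCC)O3)O1)C(=O)OCC | intermediate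
27 | (2Z,6E,2'Z,6'E)-9,9'-[(2R,2'S)-6,6'-dihydroxy-2,2',8,8'-tetramethyl-5,5'-bichromane-2,2'-diyl]bis(2,6-dimethylnona-2,6-dienoic acid) | C/C(=C/CC/C(C)=C/CC[C@@]1(C)CCc2c(c(C)cc(O)c2-c2c(O)cc(C)c3c2CC[C@@](C)(CC/C=C(\C)CC/C=C(/C)C(=O)O)O3)O1)C(=O)O | target

**Count and risks**

Total step count: 14 (13 reactions and one enantiomer separation). Longest linear sequence: 14 steps (1 → 27; both antipodes come from the same racemate).

Steps most likely to fail:

Step 7. Transmetalation and reductive elimination at two doubly ortho-substituted carbons may be slow, so that protonation of the zinc reagent and its homocoupling (which gives the homochiral diastereomer) compete with cross-coupling. The fallback replaces the in situ zinc reagent by an isolable boron nucleophile. It sets out from 11: the aryllithium 12 is quenched with 2-isopropoxy-4,4,5,5-tetramethyl-1,3,2-dioxaborolane to give 2-[(2S)-6-(methoxymethoxy)-2,8-dimethyl-2-(4-methylpent-3-en-1-yl)chroman-5-yl]-4,4,5,5-tetramethyl-1,3,2-dioxaborolane F1. F1 is purified and joined to 10 by Suzuki–Miyaura coupling (Pd(OAc)2, 2-dicyclohexylphosphino-2',6'-dimethoxybiphenyl, K3PO4, toluene/H2O, 100 °C). It comes back to the route at 14.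

Step 4. Bromination at C7, double bromination, or electrophilic attack on the side-chain alkene may compete with substitution at C5. The fallback puts the bromine on the arene before the pyran ring exists, where the substituents fix its position. It sets out from 1, which is acetylated (Ac2O, pyridine) to 4-methoxy-2-methylphenyl acetate F2. Bromination (NBS, MeCN) should then go para to the methyl and ortho to the methoxy group, giving 5-bromo-4-methoxy-2-methylphenyl acetate F3. Methanolysis (K2CO3, MeOH) gives 5-bromo-4-methoxy-2-methylphenol F4. F4 is taken through the chemistry of steps 1 to 3: condensation with 2 to (±)-5-bromo-6-methoxy-2,8-dimethyl-2-(4-methylpent-3-en-1-yl)-2H-chromene F5, hydrogenation over RhCl(PPh3)3 to (±)-5-bromo-6-methoxy-2,8-dimethyl-2-(4-methylpent-3-en-1-yl)chromane F6, and demethylation with NaSEt. It comes back to the route at 8.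

Step 10. At 138 °C the acid catalyst may exchange or remove the aryl methoxymethyl acetals, or the second chain may stop at the mixed orthoester, leaving mono-rearranged material. The fallback keeps the same C5'–C6' bond formation but uses the neutral Eschenmoser–Claisen variant. It sets out from 18, which is heated with N,N-dimethylacetamide dimethyl acetal in xylene (140 °C) to give (4E,4'E)-7,7'-[(2R,2'S)-6,6'-bis(methoxymethoxy)-2,2',8,8'-tetramethyl-5,5'-bichromane-2,2'-diyl]bis(N,N,4-trimethylhept-4-enamide) F7 through the same chair transition state. Partial reduction of the tertiary amides with Cp2Zr(H)Cl (THF, 25 °C) gives the dialdehyde, so the fallback comes back to the route at 23.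

**Further compounds**

F1 | step 7 | 2-[(2S)-6-(methoxymethoxy)-2,8-dimethyl-2-(4-methylpent-3-en-1-yl)chroman-5-yl]-4,4,5,5-tetramethyl-1,3,2-dioxaborolane | CC(C)=CCC[C@@]1(C)CCc2c(c(C)cc(OCOC)c2B2OC(C)(C)C(C)(C)O2)O1
F2 | step 4 | 4-methoxy-2-methylphenyl acetate | COc1ccc(OC(C)=O)c(C)c1
F3 | step 4 | 5-bromo-4-methoxy-2-methylphenyl acetate | COc1cc(C)c(OC(C)=O)cc1Br
F4 | step 4 | 5-bromo-4-methoxy-2-methylphenol | COc1cc(C)c(O)cc1Br
F5 | step 4 | (±)-5-bromo-6-methoxy-2,8-dimethyl-2-(4-methylpent-3-en-1-yl)-2H-chromene | COc1cc(C)c2OC(C)(CCC=C(C)C)C=Cc2c1Br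
F6 | step 4 | (±)-5-bromo-6-methoxy-2,8-dimethyl-2-(4-methylpent-3-en-1-yl)chromane | COc1cc(C)c2OC(C)(CCC=C(C)C)CCc2c1Br
F7 | step 10 | (4E,4'E)-7,7'-[(2R,2'S)-6,6'-bis(methoxymethoxy)-2,2',8,8'-tetramethyl-5,5'-bichromane-2,2'-diyl]bis(N,N,4-trimethylhept-4-enamide) | CN(C)C(=O)CC/C(C)=C/CC[C@@]1(C)CCc2c(c(C)cc(OCOC)c2-c2c(OCOC)cc(C)c3c2CC[C@@](C)(CC/C=C(\C)CCC(=O)N(C)C)O3)O1
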